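Late in larch, the flask I handed over, E crept from 47.4% at 50.0 h to 53.0% at 120 h, while Q still stood at 23.1%.

| flask | Q | J | D | Z | temperature | remark | time |
|---|---|---|---|---|---|---|---|
| larch | 26 mM | 26 mM | 104 mM | 0.52 mM | 20 °C | the very flask that is asked about, followed so far |  |
| cedar | 26 mM | 26 mM | 210 mM | 0.52 mM | 26 °C | run made earlier |  |
| flask | 26 mM | 26 mM | 104 mM | 0.52 mM | 20 °C |  | 8.0 d |

- larch (time / h: E / %, Q / %): 10.0: 25.6, 32.9; 15.0: 32.8, 32.5; 20.0: 34.7, 30.6; 30.0: 42.0, 28.0; 50.0: 47.4, 25.0; 72.0: 50.2, 22.4; 120: 53.0, 23.1
- cedar (time / h: E / %, Q / %): 0.667: 10.0, 39.0; 2.00: 24.2, 32.5; 3.00: 29.2, 29.1; 5.00: 37.8, 27.2; 8.00: 44.4, 24.1; 10.0: 48.7, 24.3; 12.0: 50.1, 22.7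

(each reading ± 1 percentage point)

- midnight: at 8.0 d raise the temperature by 20 K, then wait 8.0 d
- spring: at 8.0 d add D, 100% of the amount charged, then wait 8.0 d
- summer: at 8.0 d add Z, 100% of the amount charged, then wait 8.0 d
- dusk: at 8.0 d take out 90% of the E then present, then wait 8.0 d
- autumn: change nothing and wait 8.0 d more

- D is single-handed; Q and J are mirror images of each other, charged as a racemate, each of them at the stated concentration
- what is taken out of E is counted as made
- the analysis behind the earlier runs scatters by 1 percentage point, standard deviation
- on the list of suspects stand: D + Q -> E; D + J -> L; Q + Z <-> J + Z; 2 D -> G; D + Z -> X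
- additions bring no volume worth counting
- the handed part of D does not stay in what it makes, so the products of the two hands are mirror images too

1. E, in percent of the Q and J together first charged, at 8.0 d
2. the remedy with the largest gain of E, or "none" below 2 percentage points (midnight / spring / summer / dusk / autumn / none)
3. E present, with what was taken out counted in, in percent of the Q and J together first charged, after midnight
4. E present, with what was taken out counted in, in percent of the Q and J together first charged, after summer

I read larch as a pool of Q and J that Z keeps turning into each other, with D, my limiting reagent, taking Q out as E. At the last reading Q was half of what E had not taken, so the two hands stayed level. E made was a quarter of the D charged, and I looked to D turning on itself into G for the D not found in E.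

That loss takes two D at each turn and needs neither Q nor J. D then falls roughly as one over time, like a decay whose time constant keeps stretching, and E gains equal steps per equal ratio of time. Those two readings gave 6.4 percentage points per e-fold, so I expected 56.0% at 8.0 d.

Equal doses of D should give the pool equal exposure, so each takes the same fraction. One dose leaves 44.0%, the survival share f. A second dose should therefore add E times f, or 25 points. My note said: leave the bath and Z alone, and add D.

The forecast gave 55%, spring, 67% after midnight and 58.5% after summer, holding that “Fresh D restarts the reaction and gains most”. The flask gave 56.6%, with spring best at 27 points, 57.7% after midnight and 57.6% after summer.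

    D + Q → E (k = 1.15 M⁻¹ h⁻¹, Ea = 76.0 kJ mol⁻¹)
    D + J → L (k = 0.0443 M⁻¹ h⁻¹, Ea = 68.0 kJ mol⁻¹)
    Q + Z ⇌ J + Z, rate k3*[Z]*[Q] forward; the back reaction follows from the equilibrium constant (k = 413 M⁻¹ h⁻¹, Ea = 60.0 kJ mol⁻¹)
    2 D → G (k = 0.719 M⁻¹ h⁻¹, Ea = 60.0 kJ mol⁻¹)
    D + Z → X (k = 0.102 M⁻¹ h⁻¹, Ea = 62.0 kJ mol⁻¹)
    (constants at 20 °C)

D turning on itself is the main reason larch stalls: without that step E at 8.0 d goes from 56.6% to 95.2%. The spring gain in this flask was 27 points, where autumn's waiting gave 1 point, and it stands against my 25 points. In the neighbouring flask, the same charge run at 45 °C, D ended at 0%. There the exposure exponent grows with the ratio of the Q step's constant to the self-loss constant, so f becomes 25.3%. In that neighbouring flask Q and J together ended at 26.2%.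

The runs are simulated for an exercise; the scatter is artificial.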